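Self-condensation is slow: its first half-life at the charged [substrate] is 52.2 h, longer than the run of 25 h. The catalysed step draws on the same substrate.

    substrate + dissolved gas + catalyst → catalyst + target (k1 = 345 L² mol⁻² min⁻¹)
    catalyst + added ligand ⇌ idle complex, settled at all times (K2 = 120 L mol⁻¹)
    2 substrate → self-condensation product (k3 = 0.0114 L mol⁻¹ min⁻¹)
    gas phase ⇌ dissolved gas, rate k4*(csat - [dissolved gas]) (k4 = 0.0114 min⁻¹, csat = 1.1 mM)

in all of them: substrate 14 mM; gas phase 1.1 mM (held); catalyst 2.1 mM; time 25 h

| charge | added ligand |
|---|---|
| north-west | 5.0 mM |
| south | 10 mM |
| east | 20 mM |
| south-east | 40 mM |

- percent here means substrate units held: one self-condensation product counts as two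
- where a step has two of a species, its rate is k times that concentration squared, and two are used at each turn
- at the start none of the gas is dissolved
- "hardly changes" means that all values lie within two and a half points (for a concentration: within two and a half percent of the largest)
- run time (north-west): 25 h

1. amount of target at the end, in percent of the substrate charged for north-west, south, east, south-east, in this order
2. the shape of the row from first to last (hardly changes / falls, then rises / rises all the way / rises, then falls / falls all the way)

The target step uses one substrate per turn and self-condensation two. So the substrate going to target, over the substrate going to self-condensation, is the constant of the target step times [catalyst] times [dissolved gas], divided by two, by the self-condensation constant and by [substrate]. This is a selectivity factor.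

I set [substrate] at its charge and [dissolved gas] at saturation, 1.1 mM, and ask at which [catalyst] the two paths run level. That level is 0.841 mM, and I call it the crossing catalyst level. The ratio is then [catalyst] over this crossing level.

Ligand binding stays at balance and the catalyst is not consumed, so each flask has its own steady [catalyst]:

- north-west: [catalyst] 1.39 mM, ratio 1.65
- south: [catalyst] 1.01 mM, ratio 1.21
- east: [catalyst] 0.651 mM, ratio 0.774
- south-east: [catalyst] 0.375 mM, ratio 0.446

Reading down, the ligand grows 8.00 times, while [catalyst] shrinks 3.71 times. The ratio falls from row to row . The crossing lies between south and east .

Two things bend the ratio during a run. Dissolved gas starts at none, which lowers it, and falling [substrate] raises it. I guess that they cancel, and I read each ratio as target over self-condensation at the end. So I expect the row to fall all the way, with target ahead of self-condensation in north-west and south and behind it in east and south-east. My reckoning stops at this ratio and gives no yields.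

The forecast gives 35.2%, 29%, 21.2% and 13.7%, a row that falls all the way, on the ground that “More ligand means less free catalyst, so the yield falls throughout.”

The simulation gives 35.2%, 28.8%, 21.0% and 13.5%, a row that falls all the way.

In north-west, both substrate-consuming steps ran while [catalyst] held at 66.0% of its charge and substrate fell to 42.1%. Half of the target step's turnover up to 25 h was done by 11.2 h, and self-condensation had 71% of its turnover up to then behind it at 12.5 h. Target over self-condensation at the end reads 1.55 in north-west, against my 1.65. In south-east, with catalyst at 17.9% of its charge, it reads 0.475, against my 0.446.

Its constants are assumed; the run is a simulation.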